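**Plan**

- Retrosynthesis: the two sulfate S–O bonds and the C3–Br bond are cut first. The benzene ring is then cut at C1–C2 and C2–C3, which removes the bromine-bearing carbon C2.
- Enabling feature: with the ring numbered C1 (CH2OSO3H), C2 (Br), C3 (Br), C4 (OSO3H), C5 (OH), C6 (H), the atoms C1, C6, C5, C4, C3, the CH2O arm and both ring oxygens are C2, C3, C4, C5, C6 of the 4-pyranone ring of kojic acid. Only the ring oxygen has to be exchanged for a CBr carbon.
- Forward: kojic acid is bis-etherified; its pyranone ring is converted into the benzene ring (the only ring formed) by a bromomethylene phosphorus ylide; the C4 phenol is then unveiled, C3 brominated, C4 sulfated, the arm unveiled and sulfated, and C5 desilylated.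
- Order of sulfation: C4 is sulfated before the arm, because a benzylic sulfate para to a free phenol would collapse to a quinone methide.
- Stereochemistry: the target has no stereocenter. The regiochemistry of the two catechol oxygens comes from their origin: the pyranone carbonyl oxygen becomes the C5 silyl ether, the enol oxygen the C4 ether.

Key step: step 2

Remark: the target is drawn as the free bis(hydrogen sulfate); the sulfate intermediates are carried as sodium salts and the acid form is released only in the last work-up, cold and dilute, because aryl hydrogen sulfates hydrolyse under their own acidity.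

**Route**

Step 1
Reactants: 1 kojic acid [5-hydroxy-2-(hydroxymethyl)-4H-pyran-4-one]; 2 4-methoxybenzyl chloride
Product: 3 5-(4-methoxybenzyloxy)-2-[(4-methoxybenzyloxy)methyl]-4H-pyran-4-one
Conditions: NaH (2.4 equiv), DMF, 0 °C; 2 (2.3 equiv), Bu4NI (0.1 equiv), 0 °C → rt
Reagents that add atoms: 4-methoxybenzyl chloride (2), COc1ccc(CCl)cc1
Why: Williamson etherification, in which NaH deprotonates first the acidic enolic 5-OH and then the primary alcohol (K2CO3 would stop at the enol ether), and both oxyanions are alkylated by the iodide-activated benzylic chloride at a temperature where alkoxide addition to the pyranone is slow.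

Step 2
Reactants: 3 5-(4-methoxybenzyloxy)-2-[(4-methoxybenzyloxy)methyl]-4H-pyran-4-one; 4 tri(propan-2-yl)silyl trifluoromethanesulfonate; 5 (bromomethyl)triphenylphosphonium bromide
Product: 10 [4-bromo-2-(4-methoxybenzyloxy)-5-[(4-methoxybenzyloxy)methyl]phenoxy]tri(propan-2-yl)silane, via bromomethylidene ylide 6 (not isolated), via silyloxypyrylium triflate 7 (not isolated), via 2H-pyran phosphonium adduct 8 (not isolated), via open-chain keto phosphonium salt 9 (not isolated)
Conditions: 5 (2.4 equiv), KOt-Bu (2.3 equiv), THF, −78 °C; separately 3, i-Pr3SiOTf (1.0 equiv), 2,6-di-tert-butyl-4-methylpyridine (0.1 equiv), CH2Cl2, −78 → −40 °C; pyrylium solution added to the ylide at −78 °C, then → rt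
Reagents that add atoms: tri(propan-2-yl)silyl trifluoromethanesulfonate (4), CC(C)[Si](OS(=O)(=O)C(F)(F)F)(C(C)C)C(C)C; (bromomethyl)triphenylphosphonium bromide (5), [Br-].BrC[P+](c1ccccc1)(c1ccccc1)c1ccccc1
Why: Proposed new method: O-silylation of the vinylogous-ester carbonyl of 3 should give the 4-silyloxypyrylium triflate 7, whose unsubstituted ring carbon next to oxygen is the least hindered electrophilic site, so the carbanion of the non-stabilised bromo ylide 6 adds there to give the 2H-pyran 8, which opens by oxa-6π electrocyclic ring opening to the keto phosphonium salt 9 with a cis central double bond, and a second equivalent of 6 acts as base to regenerate the ylide at the CHBr carbon. The closest known reaction type is the conversion of 2,4,6-triarylpyrylium salts into benzenes by alkylidenetriphenylphosphoranes, together with silyl triflate activation of 4-pyranones and chromones toward carbon nucleophiles at C2; neither has been shown for a 4-silyloxypyrylium made in the flask or for a halomethylene ylide. The benzene ring closes by 6-exo-trig attack of the ylide carbon on the ketone carbonyl (an intramolecular Wittig olefination, equivalent to a thermal disrotatory 6π closure of the phosphonio trienolate) and loss of Ph3PO, which forms C1–C2 and C2–C3 of the target and aromatises the ring at once. No stereocenter is formed, and the geometry of the outer double bond of 9 is irrelevant because it becomes part of a delocalised allylic ylide. The step needs chemoselective attack at a ring carbon next to oxygen instead of C4, silicon or the CH2O protons: C4 is deactivated and shielded by its silyloxy donor, the bulky triisopropylsilyl group slows silyl transfer to the ylide, and addition at −78 °C with no free alkoxide present limits proton transfer. Attack at the substituted ring carbon next to oxygen would be harmless, since that adduct opens to an aldehyde and closes to the same arene.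

Step 3
Reactants: 10 [4-bromo-2-(4-methoxybenzyloxy)-5-[(4-methoxybenzyloxy)methyl]phenoxy]tri(propan-2-yl)silane
Product: 11 5-bromo-4-[(4-methoxybenzyloxy)methyl]-2-[tri(propan-2-yl)silyloxy]phenol
Conditions: CF3CO2H (2% v/v), C6HMe5 (3 equiv), CH2Cl2, −20 → 0 °C; NaHCO3 quench
Reagents that add atoms: none
Why: Acid-mediated SN1 ether cleavage, in which the aryl 4-methoxybenzyl ether ionises much faster than the dialkyl-type ether of the arm because a phenol is the better leaving group, pentamethylbenzene traps the 4-methoxybenzyl cation by Friedel–Crafts alkylation before it can C-benzylate the phenol, and the aryl silyl ether tolerates dilute anhydrous acid.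

Step 4
Reactants: 11 5-bromo-4-[(4-methoxybenzyloxy)methyl]-2-[tri(propan-2-yl)silyloxy]phenol
Product: 12 2,3-dibromo-4-[(4-methoxybenzyloxy)methyl]-6-[tri(propan-2-yl)silyloxy]phenol
Conditions: NBS (1.05 equiv), i-Pr2NH (10 mol %), CH2Cl2, −78 → −20 °C, dark
Reagents that add atoms: N-bromosuccinimide, O=C1CCC(=O)N1Br
Why: Amine-catalysed ortho-selective electrophilic bromination of a phenol, for which C3 is the only open ortho or para position of the free C4 hydroxyl, while C6 is meta to it and shielded by the silyl ether and the anisyl ring is far less activated.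

Step 5
Reactants: 12 2,3-dibromo-4-[(4-methoxybenzyloxy)methyl]-6-[tri(propan-2-yl)silyloxy]phenol
Product: 14 sodium 2,3-dibromo-4-[(4-methoxybenzyloxy)methyl]-6-[tri(propan-2-yl)silyloxy]phenyl sulfate, via pyridinium aryl sulfate 13 (not isolated)
Conditions: SO3·pyridine (5 equiv), pyridine, 45 °C; then aq. NaHCO3, 0 °C
Reagents that add atoms: sulfur trioxide–pyridine complex, [O-]S(=O)(=O)[n+]1ccccc1; sodium hydrogen carbonate, [Na+].OC([O-])=O
Why: O-Sulfonation of a phenol by a sulfur trioxide–amine complex, run in weakly basic pyridine so that the neutral phenol reacts without build-up of the phenoxide that could start a 1,2-silyl shift to the neighbouring oxygen.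

Step 6
Reactants: 14 sodium 2,3-dibromo-4-[(4-methoxybenzyloxy)methyl]-6-[tri(propan-2-yl)silyloxy]phenyl sulfate
Product: 15 sodium 2,3-dibromo-4-(hydroxymethyl)-6-[tri(propan-2-yl)silyloxy]phenyl sulfate
Conditions: DDQ (1.5 equiv), MeCN/pH 7 phosphate buffer (10:1), 0 °C → rt
Reagents that add atoms: none
Why: Oxidative cleavage of a 4-methoxybenzyl ether by DDQ (hydride abstraction to the oxocarbenium ion, then hydrolysis), selective because the anisyl CH2 is far more electron-rich than the benzylic CH2 of the dibromo aryl sulfate core, which also keeps the freed alcohol from being oxidised further.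

Step 7
Reactants: 15 sodium 2,3-dibromo-4-(hydroxymethyl)-6-[tri(propan-2-yl)silyloxy]phenyl sulfate
Product: 17 disodium {2,3-dibromo-4-(sulfonatooxy)-5-[tri(propan-2-yl)silyloxy]phenyl}methyl sulfate, via mixed sodium pyridinium bis-sulfate 16 (not isolated)
Conditions: SO3·pyridine (3 equiv), DMF, 0 °C → rt; then aq. NaHCO3, 0 °C
Reagents that add atoms: sulfur trioxide–pyridine complex, [O-]S(=O)(=O)[n+]1ccccc1; sodium hydrogen carbonate, [Na+].OC([O-])=O
Why: O-Sulfonation of a primary alcohol with SO3·pyridine, clean here because the only other oxygen functions are a sulfate and a silyl ether and because the para oxygen, already sulfated, can no longer expel the benzylic sulfate.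

Step 8
Reactants: 17 disodium {2,3-dibromo-4-(sulfonatooxy)-5-[tri(propan-2-yl)silyloxy]phenyl}methyl sulfate
Product: 19 [2,3-dibromo-5-hydroxy-4-(sulfooxy)phenyl]methyl hydrogen sulfate (CNP0301961.0), via disodium salt of the target 18 (not isolated)
Conditions: HF·pyridine, pyridine, THF, 0 °C → rt; volatiles removed; then 1 M HCl (2.0 equiv), 0 °C, desalting on HP-20 (H2O, then H2O/MeCN), freeze-drying
Reagents that add atoms: none
Why: Fluoride-driven cleavage of the aryl silyl ether under buffered conditions that sulfate monoester anions tolerate, followed by a plain exchange of Na+ for H+, the freed C5 phenol being meta to the arm and therefore unable to expel the benzylic sulfate.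

**Compound list**

1 | kojic acid, 5-hydroxy-2-(hydroxymethyl)-4H-pyran-4-one | OCc1cc(=O)c(O)co1 | starting material
2 | 4-methoxybenzyl chloride | COc1ccc(CCl)cc1 | starting material
3 | 5-(4-methoxybenzyloxy)-2-[(4-methoxybenzyloxy)methyl]-4H-pyran-4-one | COc1ccc(COCc2cc(=O)c(OCc3ccc(OC)cc3)co2)cc1 | intermediate
4 | tri(propan-2-yl)silyl trifluoromethanesulfonate | CC(C)[Si](OS(=O)(=O)C(F)(F)F)(C(C)C)C(C)C | starting material
5 | (bromomethyl)triphenylphosphonium bromide | [Br-].BrC[P+](c1ccccc1)(c1ccccc1)c1ccccc1 | starting material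
6 | (bromomethylidene)triphenyl-λ5-phosphane (ylide, not isolated) | BrC=P(c1ccccc1)(c1ccccc1)c1ccccc1 | intermediate
7 | 5-(4-methoxybenzyloxy)-2-[(4-methoxybenzyloxy)methyl]-4-[tri(propan-2-yl)silyloxy]pyrylium trifluoromethanesulfonate (not isolated) | COc1ccc(COCc2cc(O[Si](C(C)C)(C(C)C)C(C)C)c(OCc3ccc(OC)cc3)c[o+]2)cc1.[O-]S(=O)(=O)C(F)(F)F | intermediate
8 | {bromo[3-(4-methoxybenzyloxy)-6-[(4-methoxybenzyloxy)methyl]-4-[tri(propan-2-yl)silyloxy]-2H-pyran-2-yl]methyl}triphenylphosphonium trifluoromethanesulfonate, mixture of diastereomers (not isolated) | COc1ccc(COCC2=CC(O[Si](C(C)C)(C(C)C)C(C)C)=C(OCc3ccc(OC)cc3)C(C(Br)[P+](c3ccccc3)(c3ccccc3)c3ccccc3)O2)cc1.[O-]S(=O)(=O)C(F)(F)F | intermediate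
9 | {1-bromo-3,7-bis(4-methoxybenzyloxy)-6-oxo-4-[tri(propan-2-yl)silyloxy]hepta-2,4-dien-1-yl}triphenylphosphonium trifluoromethanesulfonate, keto carbon and C3 cis across the 4,5-double bond, 2,3-double bond geometry open (not isolated) | COc1ccc(COCC(=O)/C=C(O[Si](C(C)C)(C(C)C)C(C)C)\C(OCc2ccc(OC)cc2)=CC(Br)[P+](c2ccccc2)(c2ccccc2)c2ccccc2)cc1.[O-]S(=O)(=O)C(F)(F)F | intermediate
10 | [4-bromo-2-(4-methoxybenzyloxy)-5-[(4-methoxybenzyloxy)methyl]phenoxy]tri(propan-2-yl)silane | COc1ccc(COCc2cc(O[Si](C(C)C)(C(C)C)C(C)C)c(OCc3ccc(OC)cc3)cc2Br)cc1 | intermediate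
11 | 5-bromo-4-[(4-methoxybenzyloxy)methyl]-2-[tri(propan-2-yl)silyloxy]phenol | COc1ccc(COCc2cc(O[Si](C(C)C)(C(C)C)C(C)C)c(O)cc2Br)cc1 | intermediate
12 | 2,3-dibromo-4-[(4-methoxybenzyloxy)methyl]-6-[tri(propan-2-yl)silyloxy]phenol | COc1ccc(COCc2cc(O[Si](C(C)C)(C(C)C)C(C)C)c(O)c(Br)c2Br)cc1 | intermediate
13 | pyridinium 2,3-dibromo-4-[(4-methoxybenzyloxy)methyl]-6-[tri(propan-2-yl)silyloxy]phenyl sulfate (not isolated) | COc1ccc(COCc2cc(O[Si](C(C)C)(C(C)C)C(C)C)c(OS(=O)(=O)[O-])c(Br)c2Br)cc1.c1cc[nH+]cc1 | intermediate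
14 | sodium 2,3-dibromo-4-[(4-methoxybenzyloxy)methyl]-6-[tri(propan-2-yl)silyloxy]phenyl sulfate | COc1ccc(COCc2cc(O[Si](C(C)C)(C(C)C)C(C)C)c(OS(=O)(=O)[O-])c(Br)c2Br)cc1.[Na+] | intermediate
15 | sodium 2,3-dibromo-4-(hydroxymethyl)-6-[tri(propan-2-yl)silyloxy]phenyl sulfate | OCc1cc(O[Si](C(C)C)(C(C)C)C(C)C)c(OS(=O)(=O)[O-])c(Br)c1Br.[Na+] | intermediate
16 | sodium pyridinium {2,3-dibromo-4-(sulfonatooxy)-5-[tri(propan-2-yl)silyloxy]phenyl}methyl sulfate (not isolated) | [O-]S(=O)(=O)OCc1cc(O[Si](C(C)C)(C(C)C)C(C)C)c(OS(=O)(=O)[O-])c(Br)c1Br.[Na+].c1cc[nH+]cc1 | intermediate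
17 | disodium {2,3-dibromo-4-(sulfonatooxy)-5-[tri(propan-2-yl)silyloxy]phenyl}methyl sulfate | [O-]S(=O)(=O)OCc1cc(O[Si](C(C)C)(C(C)C)C(C)C)c(OS(=O)(=O)[O-])c(Br)c1Br.[Na+].[Na+] | intermediate
18 | disodium [2,3-dibromo-5-hydroxy-4-(sulfonatooxy)phenyl]methyl sulfate (not isolated) | [O-]S(=O)(=O)OCc1cc(O)c(OS(=O)(=O)[O-])c(Br)c1Br.[Na+].[Na+] | intermediate
19 | [2,3-dibromo-5-hydroxy-4-(sulfooxy)phenyl]methyl hydrogen sulfate | O=S(=O)(O)OCc1cc(O)c(OS(=O)(=O)O)c(Br)c1Br | target

**Count**

Total steps: 8. Longest linear sequence: 8 steps (kojic acid 1 → 19).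

**Steps most likely to fail**

Step 2. The ring transmutation may be diverted by proton transfer from the CH2O arm of the pyrylium ion to the basic ylide, by silyl transfer to the ylide carbon, or by addition at C4 without ring opening. The fallback uses known chemistry and builds the same arene from a preformed benzene ring. It sets out from 4-methoxybenzyl chloride 2 and purchased 2-bromo-4,5-dihydroxybenzaldehyde F1. Alkylation of the more acidic hydroxyl para to the formyl group (2, NaHCO3, NaI, DMF, 40 °C) would give 2-bromo-5-hydroxy-4-(4-methoxybenzyloxy)benzaldehyde F2. Silylation (i-Pr3SiCl, imidazole, DMF) would give 2-bromo-4-(4-methoxybenzyloxy)-5-[tri(propan-2-yl)silyloxy]benzaldehyde F3. Reduction (NaBH4, MeOH/THF, 0 °C) would give {2-bromo-4-(4-methoxybenzyloxy)-5-[tri(propan-2-yl)silyloxy]phenyl}methanol F4. Williamson etherification with 2 (NaH, Bu4NI, THF, 0 °C) comes back to the route at 10.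

Step 3. Chemoselectivity between the two 4-methoxybenzyl ethers may be lost, either by ionisation of the arm ether once the para oxygen is free or by C-benzylation of the phenol ring. The fallback gives up the differentiation: both ethers are removed oxidatively and the arm is taken to the aldehyde level, where no quinone methide can form. It sets out from 10. DDQ in excess (CH2Cl2/H2O, rt) should cleave both ethers and oxidise the electron-rich 4-hydroxybenzyl alcohol to 2-bromo-4-hydroxy-5-[tri(propan-2-yl)silyloxy]benzaldehyde F5. NBS bromination ortho to the phenol would give 2,3-dibromo-4-hydroxy-5-[tri(propan-2-yl)silyloxy]benzaldehyde F6. SO3·pyridine followed by NaHCO3 would give sodium 2,3-dibromo-4-formyl-6-[tri(propan-2-yl)silyloxy]phenyl sulfate F7. Reduction of the aldehyde (NaBH4, MeOH, 0 °C) comes back to the route at 15.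

Step 5. O-Sulfonation of a phenol flanked by bromine and a bulky silyl ether may be slow, and under more forcing basic conditions the silyl group may migrate to the C4 oxygen so that the wrong oxygen is sulfated. The fallback introduces the sulfate as a neutral protected diester with a much more electrophilic chlorosulfate at low temperature. It sets out from 12. 2,2,2-Trichloroethyl chlorosulfate (Et3N, DMAP, THF, 0 °C) would give 2,3-dibromo-4-[(4-methoxybenzyloxy)methyl]-6-[tri(propan-2-yl)silyloxy]phenyl 2,2,2-trichloroethyl sulfate F8. DDQ (CH2Cl2/pH 7 buffer) would give 2,3-dibromo-4-(hydroxymethyl)-6-[tri(propan-2-yl)silyloxy]phenyl 2,2,2-trichloroethyl sulfate F9. SO3·pyridine followed by NaHCO3 would give sodium {2,3-dibromo-4-[(2,2,2-trichloroethoxy)sulfonyloxy]-5-[tri(propan-2-yl)silyloxy]phenyl}methyl sulfate F10. Reductive removal of the trichloroethyl group (Zn dust, HCO2NH4, MeOH, rt) and exchange to the sodium form (NaHCO3) comes back to the route at 17.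

**Further compounds**

F1 | step 2 | 2-bromo-4,5-dihydroxybenzaldehyde (purchased) | O=Cc1cc(O)c(O)cc1Br
F2 | step 2 | 2-bromo-5-hydroxy-4-(4-methoxybenzyloxy)benzaldehyde | COc1ccc(COc2cc(Br)c(C=O)cc2O)cc1
F3 | step 2 | 2-bromo-4-(4-methoxybenzyloxy)-5-[tri(propan-2-yl)silyloxy]benzaldehyde | COc1ccc(COc2cc(Br)c(C=O)cc2O[Si](C(C)C)(C(C)C)C(C)C)cc1
F4 | step 2 | {2-bromo-4-(4-methoxybenzyloxy)-5-[tri(propan-2-yl)silyloxy]phenyl}methanol | COc1ccc(COc2cc(Br)c(CO)cc2O[Si](C(C)C)(C(C)C)C(C)C)cc1
F5 | step 3 | 2-bromo-4-hydroxy-5-[tri(propan-2-yl)silyloxy]benzaldehyde | O=Cc1cc(O[Si](C(C)C)(C(C)C)C(C)C)c(O)cc1Br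
F6 | step 3 | 2,3-dibromo-4-hydroxy-5-[tri(propan-2-yl)silyloxy]benzaldehyde | O=Cc1cc(O[Si](C(C)C)(C(C)C)C(C)C)c(O)c(Br)c1Br
F7 | step 3 | sodium 2,3-dibromo-4-formyl-6-[tri(propan-2-yl)silyloxy]phenyl sulfate | O=Cc1cc(O[Si](C(C)C)(C(C)C)C(C)C)c(OS(=O)(=O)[O-])c(Br)c1Br.[Na+]
F8 | step 5 | 2,3-dibromo-4-[(4-methoxybenzyloxy)methyl]-6-[tri(propan-2-yl)silyloxy]phenyl 2,2,2-trichloroethyl sulfate | COc1ccc(COCc2cc(O[Si](C(C)C)(C(C)C)C(C)C)c(OS(=O)(=O)OCC(Cl)(Cl)Cl)c(Br)c2Br)cc1
F9 | step 5 | 2,3-dibromo-4-(hydroxymethyl)-6-[tri(propan-2-yl)silyloxy]phenyl 2,2,2-trichloroethyl sulfate | OCc1cc(O[Si](C(C)C)(C(C)C)C(C)C)c(OS(=O)(=O)OCC(Cl)(Cl)Cl)c(Br)c1Br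
F10 | step 5 | sodium {2,3-dibromo-4-[(2,2,2-trichloroethoxy)sulfonyloxy]-5-[tri(propan-2-yl)silyloxy]phenyl}methyl sulfate | [O-]S(=O)(=O)OCc1cc(O[Si](C(C)C)(C(C)C)C(C)C)c(OS(=O)(=O)OCC(Cl)(Cl)Cl)c(Br)c1Br.[Na+]
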